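(Readings and results were computed for substances that don't exist, noise included.)

I decide to read the tops of these curves as a balance between making and losing target, not as a resting point, and to find what that reading does to the maple run. That run has cedar's charge and is asked about 100 min beyond cedar's last reading.

| flask | substrate | coupling partner | time |
|---|---|---|---|
| cedar | 80.0 mM | 120 mM |  |
| ash | 48.0 mM | 88.0 mM |  |
| oak | 240 mM | 120 mM |  |
| maple | 80.0 mM | 120 mM | 120 min |

- cedar run (time / min: [target] / mM): 1.5: 8.4; 4.6: 18.8; 8.8: 31.2; 14: 41.1; 20: 44.2
- ash run (time / min: [target] / mM): 1.5: 3.6; 4.6: 6.5; 8.8: 15.1; 14: 19.0; 20: 21.2
- oak run (time / min: [target] / mM): 1.5: 21.1; 4.6: 56.1; 8.8: 80.4; 14: 88.9; 20: 87.0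

(readings scatter by 0.8 mM)

- how the opening rate goes with [substrate] round the charge of the cedar run: the exponent of the rate at two percent of substrate gone to target (one fixed amount of target, the same in the runs compared)
- how the opening rate goes with [coupling partner] round the charge of the cedar run: the exponent of the rate at two percent of substrate gone to target
- target in the maple run at 120 min, as a share of the substrate charged

- Overall: substrate + coupling partner -> target.
- Constant volume, constant temperature.
- An order is taken over about fifteen percent of the charge, up and down.

How fast is target still made at the oak top? The first oak reading gives an opening rate of 14.1 mM min⁻¹. I scale this with the product of the two reagents, taking off the 88.9 mM of target read at 14 min, and get 2.30 mM min⁻¹. Oak's readings then change by 1.90 mM, against a scatter of a difference of 1.13 mM, so I take the flow out to equal the flow in.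

What follows is the lifetime of target, the standing stock divided by the flow through it: 38.7 min.

What does this leave in cedar's charge? I replace cedar's curve by the mean of its readings, 28.7 mM. Over 20 min that mean loses 14.8 mM, which leaves 21.0 mM of substrate. Target standing at 20 min keeps a fraction 0.0756 up to 120 min. If that substrate turned at once, the share at 120 min is 6.16 %; if it turned at the very end, 30.4 %. I commit to that bracket.

The forecast says “this looks like a reversible reaction reaching equilibrium” and gives orders of 1 in substrate and 1 in coupling partner, which I share, and 58 % (54 % to 62 %) for maple. My upper end lies lower than its figure.

The maple run gives 14.9 %, with orders 1.0 and 1.0.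

    substrate + coupling partner → target (0.4896 M⁻¹ min⁻¹)
    substrate + coupling partner + target → 2 target (7.320 M⁻² min⁻¹)
    target → decomposed product (0.01944 min⁻¹)

Fitted with the main steps alone, the root mean square residual is 6.2 in units of the scatter. Maple's share is 11.9 mM of target. My estimated lifetime of 38.7 min puts the loss of that target at 120 min at 0.307 mM min⁻¹, and the last step of the scheme, with a lifetime of 51.4 min, puts it at 0.232 mM min⁻¹. On the ash run's last reading that step draws 0.412 mM min⁻¹, while the ash run's last two readings show a net rise of 0.367 mM min⁻¹.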